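The runs are calculated for substances that don't exist; scatter was added.

An order measured against the charge need not be the order of the step, and a simulation fitted to one charge can hide the difference. The flask below and the earlier eta run differ in their charge of reagent.

| flask | substrate | reagent | free catalyst | remark |
|---|---|---|---|---|
| eta | 2.2 M | 0.50 equiv | 5 mol% | run made earlier |
| flask | 2.2 M | 1.00 equiv | 5 mol% |  |

eta run (percent of the substrate charged)

| time / min | product / % | substrate / % |
|---|---|---|
| 0.333 | 2.3 | 98.7 |
| 0.500 | 2.5 | 96.8 |
| 0.833 | 4.7 | 98.9 |
| 1.33 | 3.7 | 95.9 |
| 2.00 | 8.7 | 91.7 |
| 3.00 | 11.6 | 89.9 |
| 5.00 | 16.3 | 84.6 |

(standard deviation of a reading: 1 percentage point)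

- the earlier runs were read with a standard deviation of 1 percentage point
- no earlier run changes the charge of reagent; that part of a forecast is a guess

1. apparent order in reagent when 50 % of the substrate are converted (percent change of the rate of making product for one percent more reagent charged)

The flask looks contradictory at first: at 50 % conversion it still holds half of its reagent, which seems plentiful, yet the rate at that point should respond strongly to the charge. My own reckoning clears this up. At a fixed conversion, the reaction has used the same amount of reagent whatever was charged, so any extra reagent is still there. One percent more charge is therefore a larger percentage of what is left. The charge leverage, reagent charged over reagent left at the chosen conversion, is 2.00 here. The eta run never changes the charge, so the step's own order in reagent is a guess. Taking it as one, I expect an apparent order equal to the leverage, 2.00.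

The forecast is lower, at 1.5. It shares the doubling, since “one percent more charge means two percent more remaining reagent”, but sets the local order at 0.5 to 1.

The flask gives 2.2, above the leverage.

    substrate + reagent + free catalyst → product + free catalyst, rate k1*[substrate]*[reagent]*[free catalyst]/(1 + ([substrate]/sat1)) (6.83 M, k = 0.00861 /M²/s)
    reagent + free catalyst → spent catalyst (k = 9.88 × 10⁻⁴ /M/s)

Both steps in the flask carry reagent and free catalyst as factors, and the step to product used reagent faster than the step to spent catalyst, by 12 to one at 3.49 min and 9.2 to one at 15.0 min. Each spent catalyst takes one reagent, so by 50 % conversion, reached in the flask at 29.1 min, the loss to the catalyst is no more than the loading of 5 mol%, which leaves at least 45.0 % of the reagent charged and a leverage of at most 2.22.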